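The benzene ring (C4a, C5, C6, C7, C8, C8a) is built last, onto a finished enantiopure oxane. That ring is a hydroquinone whose O1 on C8a is etherified and whose para 6-OH is free. It carries methyls on C7 and C8 and hydrogen on C5, which is the imprint of an alkoxycarbene, 2-butyne and CO. A single Dötz benzannulation makes C8–C8a, C6–C7 and C5–C6 and delivers the chroman-6-ol. Its precursor is the Cr(CO)5 complex of a 6,6-disubstituted 3-methyleneoxan-2-ylidene, whose stereocentre comes from a Sharpless epoxide. The C3=C4 bond is added late, after all heated steps, since 2H-chromenes can racemise by reversible ring opening.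

Key step: step 10

Remark on the target: the SMILES encodes (S) at C2, E at C3′=C4′ and E at C7′=C8′ (carboxyl carbon trans to C6′).
Remark on notation: chromium carbonyls are written in the Cr=C=O valence-bond style. The η6-arene tricarbonylchromium intermediate of the key step is written as arene and Cr(CO)3 joined by a dot, because SMILES has no hapticity.

Step 1
Reactants: 1 geranyl acetate
Product: 2 (2E,6E)-8-hydroxy-3,7-dimethylocta-2,6-dien-1-yl acetate
Conditions: SeO2 (cat.), t-BuOOH, salicylic acid (cat.), CH2Cl2, 0 °C to rt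
Reagents that add atoms: tert-butyl hydroperoxide, CC(C)(C)OO
Why: Catalytic SeO2 allylic oxidation (ene reaction, then [2,3]-sigmatropic shift) picks the electron-richer terminal alkene, which no allylic acetate deactivates, and by its usual E rule hydroxylates the methyl group trans to the chain, so C5′ is oxygenated with the C3′=C4′ geometry already correct.

Step 2
Reactants: 2 (2E,6E)-8-hydroxy-3,7-dimethylocta-2,6-dien-1-yl acetate
Product: 3 (2E,6E)-8-(tert-butyldimethylsilyloxy)-3,7-dimethylocta-2,6-dien-1-yl acetate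
Conditions: TBSCl, imidazole, CH2Cl2, rt
Reagents that add atoms: tert-butyldimethylsilyl chloride, CC(C)(C)[Si](C)(C)Cl
Why: Standard silylation of a primary allylic alcohol gives an ether that withstands the hydride, organolithium and chromium(0) chemistry ahead.

Step 3
Reactants: 3 (2E,6E)-8-(tert-butyldimethylsilyloxy)-3,7-dimethylocta-2,6-dien-1-yl acetate
Product: 4 (2E,6E)-8-(tert-butyldimethylsilyloxy)-3,7-dimethylocta-2,6-dien-1-ol
Conditions: K2CO3 (cat.), MeOH, rt
Reagents that add atoms: none
Why: Base-catalysed transesterification with methanol removes the acetate without touching the silyl ether or either E-alkene.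

Step 4
Reactants: 4 (2E,6E)-8-(tert-butyldimethylsilyloxy)-3,7-dimethylocta-2,6-dien-1-ol
Product: 5 [(2S,3S)-3-[(3E)-5-(tert-butyldimethylsilyloxy)-4-methylpent-3-en-1-yl]-3-methyloxiran-2-yl]methanol
Conditions: Ti(OiPr)4 (cat.), L-(+)-diethyl tartrate (cat.), t-BuOOH, 4 Å MS, CH2Cl2, −20 °C
Reagents that add atoms: tert-butyl hydroperoxide, CC(C)(C)OO
Why: The Sharpless asymmetric epoxidation acts only on the alkene that carries the free allylic hydroxyl, and with L-(+)-tartrate an allylic alcohol of the geraniol type gives the (2S,3S)-epoxide, which sets the tertiary C–O stereocentre that becomes C2 of the chromene and is never broken afterwards.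

Step 5
Reactants: 5 [(2S,3S)-3-[(3E)-5-(tert-butyldimethylsilyloxy)-4-methylpent-3-en-1-yl]-3-methyloxiran-2-yl]methanol
Product: 6 (3S,6E)-8-(tert-butyldimethylsilyloxy)-3,7-dimethyloct-6-ene-1,3-diol
Conditions: Red-Al, THF, 0 °C to rt
Reagents that add atoms: none
Why: In this hydroxyl-directed reductive epoxide opening the aluminate bound to O1 delivers hydride to C2, the less substituted epoxide carbon, so the 1,3-diol forms with the tertiary C3–O bond and its configuration intact.

Step 6
Reactants: 6 (3S,6E)-8-(tert-butyldimethylsilyloxy)-3,7-dimethyloct-6-ene-1,3-diol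
Product: 8 (3S,6E)-8-(tert-butyldimethylsilyloxy)-3,7-dimethyl-3-(trimethylsilyloxy)oct-6-en-1-yl 4-methylbenzenesulfonate, via hydroxy tosylate 7 (not isolated)
Conditions: TsCl, Et3N (excess), DMAP (cat.), CH2Cl2, 0 °C; then TMSOTf, 0 °C
Reagents that add atoms: 4-toluenesulfonyl chloride, Cc1ccc(cc1)S(=O)(=O)Cl; trimethylsilyl triflate, C[Si](C)(C)OS(=O)(=O)C(F)(F)F
Why: Selective sulfonylation takes the primary hydroxyl far faster than the tertiary one, and capping the latter as a TMS ether in the same flask blocks the 4-exo-tet closure to an oxetane that a free tertiary alkoxide would undergo under the basic conditions of step 7.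

Step 7
Reactants: 8 (3S,6E)-8-(tert-butyldimethylsilyloxy)-3,7-dimethyl-3-(trimethylsilyloxy)oct-6-en-1-yl 4-methylbenzenesulfonate; 9 trimethylsilylacetylene
Product: 11 (5S,8E)-10-(tert-butyldimethylsilyloxy)-5,9-dimethyldec-8-en-1-yn-5-ol, via bis-silylated alkyne 10 (not isolated)
Conditions: 9, n-BuLi, THF, −78 °C; then 8, DMPU, −78 °C to rt; then K2CO3 (cat.), MeOH, rt
Reagents that add atoms: none
Why: SN2 alkylation of a lithium acetylide by an unhindered primary tosylate in a dipolar co-solvent adds the two carbons that become C4a and C8a, and carbonate in methanol then strips the alkynyl and the tertiary O-trimethylsilyl groups while the primary TBS ether stays.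

Step 8
Reactants: 11 (5S,8E)-10-(tert-butyldimethylsilyloxy)-5,9-dimethyldec-8-en-1-yn-5-ol; 12 chromium hexacarbonyl
Product: 13 pentacarbonyl{(6R)-6-[(3E)-5-(tert-butyldimethylsilyloxy)-4-methylpent-3-en-1-yl]-6-methyloxan-2-ylidene}chromium(0) (same spatial arrangement as in 11; only the CIP ranking changes)
Conditions: 12, hν, THF, −10 °C; then 11, rt, dark, no amine base
Reagents that add atoms: none
Why: In this alkynol cycloisomerisation at a Cr(CO)5 template the terminal alkyne displaces THF and rearranges to the chromium vinylidene, and the tethered hydroxyl adds to its electrophilic α-carbon, which for a pent-4-yn-1-ol closes the six-membered 2-oxacycloalkylidene ring (helped by the gem-disubstituted carbinol carbon), while leaving out amine base keeps the carbene from collapsing to the cyclic enol ether.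

Step 9
Reactants: 13 pentacarbonyl{(6R)-6-[(3E)-5-(tert-butyldimethylsilyloxy)-4-methylpent-3-en-1-yl]-6-methyloxan-2-ylidene}chromium(0)
Product: 15 pentacarbonyl{(6S)-6-[(3E)-5-(tert-butyldimethylsilyloxy)-4-methylpent-3-en-1-yl]-6-methyl-3-methylideneoxan-2-ylidene}chromium(0), via Mannich base 14 (not isolated)
Conditions: CH2=NMe2+ I− (2.5 equiv), Et3N (2.5 equiv), CH2Cl2, 0 °C to rt, dark; short silica plug, used at once
Reagents that add atoms: Eschenmoser's salt, C=[N+](C)C.[I-]
Why: The α-CH2 of a Fischer alkoxycarbene is acidic enough for triethylamine, so a Mannich reaction with the preformed iminium salt and E1cB loss of the amine install the exocyclic methylene (the future C5), as is known for 2-oxacyclopentylidene chromium complexes, and the excess iminium salt binds the liberated dimethylamine as the aminal before it can attack the carbene carbon or the new acceptor alkene.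

Step 10
Reactants: 15 pentacarbonyl{(6S)-6-[(3E)-5-(tert-butyldimethylsilyloxy)-4-methylpent-3-en-1-yl]-6-methyl-3-methylideneoxan-2-ylidene}chromium(0); 16 2-butyne
Product: 18 (2S)-2-[(3E)-5-(tert-butyldimethylsilyloxy)-4-methylpent-3-en-1-yl]-2,7,8-trimethylchroman-6-ol, via tricarbonylchromium arene complex 17 (not isolated)
Conditions: 16 (5 equiv), t-BuOMe (0.05 M, degassed), sealed tube, 50 °C; then air, daylight, Et2O, rt
Reagents that add atoms: none
Why: Mild heating expels one cis-CO from 15, 2-butyne binds and inserts into the Cr=C8a bond (C8–C8a), a carbonyl ligand migrates onto the new carbene carbon C7 (C6–C7) to give a chromium-bound dienylketene, and the ketene carbon C6 then bonds to the exocyclic methylene carbon C5 (C5–C6); tautomerisation of the resulting cyclohexadienone gives the phenol as its Cr(CO)3 complex 17, which air and light demetalate. The closest known reaction type is the Dötz benzannulation of alkenyl(alkoxy)carbene chromium complexes with internal alkynes to 4-alkoxyphenols, used here on a complex whose alkoxy oxygen and alkenyl group are tied together in the oxane ring. The only ring closed is the benzene ring, by a 6π-electrocyclisation of the dienylketene, and because C8a and C4a are adjacent ring atoms that both carry exocyclic π bonds the oxane locks this diene part s-cis, which is the geometry the closure needs. No stereocentre is created, and C2 is a fully substituted carbon that takes no part, so the configuration set in step 4 is carried through. The step needs CO insertion and phenol formation to outrun cyclobutenone, furan and five-membered-ring products as well as oligomerisation of the acceptor alkene: the alkoxy donor on the carbene carbon, a small dialkylalkyne in excess, an ether solvent, about 50 °C and high dilution favour the phenol, the symmetrical alkyne leaves no regiochemical choice, and the remote trisubstituted chain alkene is too hindered to compete for chromium. Since O1 sits on the carbene carbon from the start and the 6-OH is born from a carbonyl ligand, no later step has to tell the two hydroquinone oxygens apart.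

Step 11
Reactants: 18 (2S)-2-[(3E)-5-(tert-butyldimethylsilyloxy)-4-methylpent-3-en-1-yl]-2,7,8-trimethylchroman-6-ol
Product: 19 (2S)-6-(tert-butyldimethylsilyloxy)-2-[(3E)-5-(tert-butyldimethylsilyloxy)-4-methylpent-3-en-1-yl]-2,7,8-trimethylchroman
Conditions: TBSCl, imidazole, DMF, rt
Reagents that add atoms: tert-butyldimethylsilyl chloride, CC(C)(C)[Si](C)(C)Cl
Why: Silylation of the phenol gives an aryl TBS ether that, unlike an aryl ester, survives the azaenolate of step 15, keeps the arene electron-rich for step 18 and falls off in the final hydroxide step without a step of its own.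

Step 12
Reactants: 19 (2S)-6-(tert-butyldimethylsilyloxy)-2-[(3E)-5-(tert-butyldimethylsilyloxy)-4-methylpent-3-en-1-yl]-2,7,8-trimethylchroman
Product: 20 (2E)-5-[(2S)-6-(tert-butyldimethylsilyloxy)-2,7,8-trimethylchroman-2-yl]-2-methylpent-2-en-1-ol
Conditions: camphorsulfonic acid (cat.), MeOH/CH2Cl2, 0 °C
Reagents that add atoms: none
Why: In acid-catalysed methanolysis a primary alkyl TBS ether is cleaved much faster than an aryl TBS ether, whose oxygen is hardly basic, so only the C5′ hydroxyl is released.

Step 13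
Reactants: 20 (2E)-5-[(2S)-6-(tert-butyldimethylsilyloxy)-2,7,8-trimethylchroman-2-yl]-2-methylpent-2-en-1-ol
Product: 21 (2S)-2-[(3E)-5-bromo-4-methylpent-3-en-1-yl]-6-(tert-butyldimethylsilyloxy)-2,7,8-trimethylchroman
Conditions: CBr4, PPh3, CH2Cl2, 0 °C
Reagents that add atoms: carbon tetrabromide, BrC(Br)(Br)Br
Why: The Appel reaction converts the primary allylic alcohol through its oxyphosphonium salt by SN2 under neutral conditions, so neither an allylic shift nor loss of the E geometry is expected.

Step 14
Reactants: 22 acetaldehyde; 23 cyclohexylamine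
Product: 24 (E)-N-ethylidenecyclohexylamine
Conditions: neat, 0 °C; KOH pellets; distillation
Reagents that add atoms: none
Why: Simple condensation of an aldehyde with a primary amine gives the aldimine once the water is taken up by the drying agent.

Step 15
Reactants: 21 (2S)-2-[(3E)-5-bromo-4-methylpent-3-en-1-yl]-6-(tert-butyldimethylsilyloxy)-2,7,8-trimethylchroman; 24 (E)-N-ethylidenecyclohexylamine
Product: 26 (4E)-7-[(2S)-6-(tert-butyldimethylsilyloxy)-2,7,8-trimethylchroman-2-yl]-4-methylhept-4-enal, via alkylated imine 25 (not isolated)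
Conditions: 24, LDA, THF, 0 °C; then 21, −78 to −20 °C; then aq. AcOH/NaOAc buffer (pH 4.5), rt
Reagents that add atoms: water, O
Why: In this metalloenamine alkylation the lithiated aldimine attacks the primary allylic bromide by SN2 at C5′ (the SN2′ terminus C3′ is more hindered) and forms C5′–C6′, and buffered hydrolysis of the imine releases the two-carbon-longer aldehyde in the same operation, so no redox adjustment is needed.

Step 16
Reactants: 27 methyl (triphenylphosphoranylidene)acetate; 28 5-bromo-2-methylpent-2-ene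
Product: 30 methyl 6-methyl-2-(triphenylphosphoranylidene)hept-5-enoate, via phosphonium bromide 29 (not isolated)
Conditions: NaI (cat.), MeCN, 80 °C; then 1 M NaOH, CH2Cl2, rt
Reagents that add atoms: none
Why: C-Alkylation of the stabilised ylide by the primary bromide gives the phosphonium salt, and aqueous hydroxide deprotonates it to the α-substituted stabilised ylide, which brings in C8′–C12′, the ester carbon and both terminal methyls that the parent ylide alone would lack.

Step 17
Reactants: 26 (4E)-7-[(2S)-6-(tert-butyldimethylsilyloxy)-2,7,8-trimethylchroman-2-yl]-4-methylhept-4-enal; 30 methyl 6-methyl-2-(triphenylphosphoranylidene)hept-5-enoate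
Product: 31 methyl (2E,6E)-9-[(2S)-6-(tert-butyldimethylsilyloxy)-2,7,8-trimethylchroman-2-yl]-6-methyl-2-(4-methylpent-3-en-1-yl)nona-2,6-dienoate
Conditions: toluene, 90 °C
Reagents that add atoms: none
Why: The Wittig reaction of an α-branched ester-stabilised ylide with an unbranched aldehyde places the ester trans to the aldehyde chain, which is the E-enoate of the target, and the heating is harmless because the heterocycle is still a configurationally inert chroman.

Step 18
Reactants: 31 methyl (2E,6E)-9-[(2S)-6-(tert-butyldimethylsilyloxy)-2,7,8-trimethylchroman-2-yl]-6-methyl-2-(4-methylpent-3-en-1-yl)nona-2,6-dienoate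
Product: 32 methyl (2E,6E)-9-[(2S)-6-(tert-butyldimethylsilyloxy)-2,7,8-trimethyl-2H-chromen-2-yl]-6-methyl-2-(4-methylpent-3-en-1-yl)nona-2,6-dienoate
Conditions: DDQ (1.2 equiv), 1,4-dioxane, 60–70 °C, dark, stopped at full conversion
Reagents that add atoms: none
Why: In the DDQ dehydrogenation of a chroman, hydride leaves C4 to give a benzylic cation stabilised by O1 through C8a and loss of a C3 proton gives the 2H-chromene, while the isolated trisubstituted alkenes and the enoate offer no comparably stabilised cation, no allylic ether is left at this stage, C2 bears no hydrogen so oxidation stops there, and short moderate heating in the dark guards C2 against electrocyclic ring opening.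

Step 19
Reactants: 32 methyl (2E,6E)-9-[(2S)-6-(tert-butyldimethylsilyloxy)-2,7,8-trimethyl-2H-chromen-2-yl]-6-methyl-2-(4-methylpent-3-en-1-yl)nona-2,6-dienoate
Product: 33 (2E,6E)-9-[(2S)-6-hydroxy-2,7,8-trimethyl-2H-chromen-2-yl]-6-methyl-2-(4-methylpent-3-en-1-yl)nona-2,6-dienoic acid (target)
Conditions: LiOH (excess), THF/MeOH/H2O, 45 °C, argon, dark; then cold 1 M HCl to pH 3
Reagents that add atoms: lithium hydroxide, [Li+].[OH-]
Why: Hydroxide saponifies the methyl ester and cleaves the base-labile aryl silyl ether in one operation, and the low temperature together with exclusion of air and light protects the oxidisable chromenol and its C2 configuration.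

Compound list
1 | geranyl acetate | CC(C)=CCC/C(C)=C/COC(C)=O | starting material
2 | (2E,6E)-8-hydroxy-3,7-dimethylocta-2,6-dien-1-yl acetate | OC/C(C)=C/CC/C(C)=C/COC(C)=O | intermediate
3 | (2E,6E)-8-(tert-butyldimethylsilyloxy)-3,7-dimethylocta-2,6-dien-1-yl acetate | CC(C)(C)[Si](C)(C)OC/C(C)=C/CC/C(C)=C/COC(C)=O | intermediate
4 | (2E,6E)-8-(tert-butyldimethylsilyloxy)-3,7-dimethylocta-2,6-dien-1-ol | CC(C)(C)[Si](C)(C)OC/C(C)=C/CC/C(C)=C/CO | intermediate
5 | [(2S,3S)-3-[(3E)-5-(tert-butyldimethylsilyloxy)-4-methylpent-3-en-1-yl]-3-methyloxiran-2-yl]methanol | CC(C)(C)[Si](C)(C)OC/C(C)=C/CC[C@]1(C)O[C@H]1CO | intermediate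
6 | (3S,6E)-8-(tert-butyldimethylsilyloxy)-3,7-dimethyloct-6-ene-1,3-diol | CC(C)(C)[Si](C)(C)OC/C(C)=C/CC[C@](C)(O)CCO | intermediate
7 | (3S,6E)-8-(tert-butyldimethylsilyloxy)-3-hydroxy-3,7-dimethyloct-6-en-1-yl 4-methylbenzenesulfonate | CC(C)(C)[Si](C)(C)OC/C(C)=C/CC[C@](C)(O)CCOS(=O)(=O)c1ccc(C)cc1 | intermediate
8 | (3S,6E)-8-(tert-butyldimethylsilyloxy)-3,7-dimethyl-3-(trimethylsilyloxy)oct-6-en-1-yl 4-methylbenzenesulfonate | CC(C)(C)[Si](C)(C)OC/C(C)=C/CC[C@](C)(O[Si](C)(C)C)CCOS(=O)(=O)c1ccc(C)cc1 | intermediate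
9 | trimethylsilylacetylene | C#C[Si](C)(C)C | starting material
10 | (5S,8E)-10-(tert-butyldimethylsilyloxy)-5,9-dimethyl-1-(trimethylsilyl)-5-(trimethylsilyloxy)dec-8-en-1-yne | CC(C)(C)[Si](C)(C)OC/C(C)=C/CC[C@](C)(O[Si](C)(C)C)CCC#C[Si](C)(C)C | intermediate
11 | (5S,8E)-10-(tert-butyldimethylsilyloxy)-5,9-dimethyldec-8-en-1-yn-5-ol | CC(C)(C)[Si](C)(C)OC/C(C)=C/CC[C@](C)(O)CCC#C | intermediate
12 | chromium hexacarbonyl | O=C=[Cr](=C=O)(=C=O)(=C=O)(=C=O)=C=O | starting material
13 | pentacarbonyl{(6R)-6-[(3E)-5-(tert-butyldimethylsilyloxy)-4-methylpent-3-en-1-yl]-6-methyloxan-2-ylidene}chromium(0) | CC(C)(C)[Si](C)(C)OC/C(C)=C/CC[C@@]1(C)CCCC(=[Cr](=C=O)(=C=O)(=C=O)(=C=O)=C=O)O1 | intermediate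
14 | pentacarbonyl{(6S)-6-[(3E)-5-(tert-butyldimethylsilyloxy)-4-methylpent-3-en-1-yl]-3-[(dimethylamino)methyl]-6-methyloxan-2-ylidene}chromium(0), C3 epimers | CC(C)(C)[Si](C)(C)OC/C(C)=C/CC[C@@]1(C)CCC(CN(C)C)C(=[Cr](=C=O)(=C=O)(=C=O)(=C=O)=C=O)O1 | intermediate
15 | pentacarbonyl{(6S)-6-[(3E)-5-(tert-butyldimethylsilyloxy)-4-methylpent-3-en-1-yl]-6-methyl-3-methylideneoxan-2-ylidene}chromium(0) | CC(C)(C)[Si](C)(C)OC/C(C)=C/CC[C@@]1(C)CCC(=C)C(=[Cr](=C=O)(=C=O)(=C=O)(=C=O)=C=O)O1 | intermediate
16 | 2-butyne | CC#CC | starting material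
17 | tricarbonyl(η6-arene)chromium(0) complex of 18, metal on either arene face | CC(C)(C)[Si](C)(C)OC/C(C)=C/CC[C@@]1(C)CCc2cc(O)c(C)c(C)c2O1.O=C=[Cr](=C=O)=C=O | intermediate
18 | (2S)-2-[(3E)-5-(tert-butyldimethylsilyloxy)-4-methylpent-3-en-1-yl]-2,7,8-trimethylchroman-6-ol | CC(C)(C)[Si](C)(C)OC/C(C)=C/CC[C@@]1(C)CCc2cc(O)c(C)c(C)c2O1 | intermediate
19 | (2S)-6-(tert-butyldimethylsilyloxy)-2-[(3E)-5-(tert-butyldimethylsilyloxy)-4-methylpent-3-en-1-yl]-2,7,8-trimethylchroman | CC(C)(C)[Si](C)(C)OC/C(C)=C/CC[C@@]1(C)CCc2cc(O[Si](C)(C)C(C)(C)C)c(C)c(C)c2O1 | intermediate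
20 | (2E)-5-[(2S)-6-(tert-butyldimethylsilyloxy)-2,7,8-trimethylchroman-2-yl]-2-methylpent-2-en-1-ol | OC/C(C)=C/CC[C@@]1(C)CCc2cc(O[Si](C)(C)C(C)(C)C)c(C)c(C)c2O1 | intermediate
21 | (2S)-2-[(3E)-5-bromo-4-methylpent-3-en-1-yl]-6-(tert-butyldimethylsilyloxy)-2,7,8-trimethylchroman | BrC/C(C)=C/CC[C@@]1(C)CCc2cc(O[Si](C)(C)C(C)(C)C)c(C)c(C)c2O1 | intermediate
22 | acetaldehyde | CC=O | starting material
23 | cyclohexylamine | NC1CCCCC1 | starting material
24 | (E)-N-ethylidenecyclohexylamine | C/C=N/C1CCCCC1 | intermediate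
25 | N-cyclohexyl imine of aldehyde 26 | C1CCCCC1/N=C/CC/C(C)=C/CC[C@@]2(C)CCc3cc(O[Si](C)(C)C(C)(C)C)c(C)c(C)c3O2 | intermediate
26 | (4E)-7-[(2S)-6-(tert-butyldimethylsilyloxy)-2,7,8-trimethylchroman-2-yl]-4-methylhept-4-enal | O=CCC/C(C)=C/CC[C@@]1(C)CCc2cc(O[Si](C)(C)C(C)(C)C)c(C)c(C)c2O1 | intermediate
27 | methyl (triphenylphosphoranylidene)acetate | COC(=O)C=P(c1ccccc1)(c1ccccc1)c1ccccc1 | starting material
28 | 5-bromo-2-methylpent-2-ene | CC(C)=CCCBr | starting material
29 | (1-methoxy-6-methyl-1-oxohept-5-en-2-yl)triphenylphosphonium bromide | COC(=O)C(CCC=C(C)C)[P+](c1ccccc1)(c1ccccc1)c1ccccc1.[Br-] | intermediate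
30 | methyl 6-methyl-2-(triphenylphosphoranylidene)hept-5-enoate | COC(=O)C(CCC=C(C)C)=P(c1ccccc1)(c1ccccc1)c1ccccc1 | intermediate
31 | methyl (2E,6E)-9-[(2S)-6-(tert-butyldimethylsilyloxy)-2,7,8-trimethylchroman-2-yl]-6-methyl-2-(4-methylpent-3-en-1-yl)nona-2,6-dienoate | CC(C)=CCC/C(=C\CC/C(C)=C/CC[C@@]1(C)CCc2cc(O[Si](C)(C)C(C)(C)C)c(C)c(C)c2O1)C(=O)OC | intermediate
32 | methyl (2E,6E)-9-[(2S)-6-(tert-butyldimethylsilyloxy)-2,7,8-trimethyl-2H-chromen-2-yl]-6-methyl-2-(4-methylpent-3-en-1-yl)nona-2,6-dienoate | CC(C)=CCC/C(=C\CC/C(C)=C/CC[C@@]1(C)C=Cc2cc(O[Si](C)(C)C(C)(C)C)c(C)c(C)c2O1)C(=O)OC | intermediate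
33 | (2E,6E)-9-[(2S)-6-hydroxy-2,7,8-trimethyl-2H-chromen-2-yl]-6-methyl-2-(4-methylpent-3-en-1-yl)nona-2,6-dienoic acid | CC(C)=CCC/C(=C\CC/C(C)=C/CC[C@@]1(C)C=Cc2cc(O)c(C)c(C)c2O1)C(=O)O | target

Total step count: 19. Longest linear sequence: 17 (steps 1–13, 15, 17–19). Steps 14 and 16 are side branches.

Steps most likely to fail

1. Step 10.
- **Risk:** The electron-poor exocyclic alkene of 15 may oligomerise before the alkyne is taken up. The vinylcarbene stage may also leak away from CO insertion.
- **Approach:** The arene is bought instead of built, and O1–C8a is made by oxidative ketalisation, so the C2–O bond is again never broken. The fallback sets out from tosylate 8 and comes back at 18.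
- **Aryl partner:** 2,3-Dimethylhydroquinone is monomethylated (MeI, K2CO3, acetone) to 4-methoxy-2,3-dimethylphenol F1. Silylation (TBSCl, imidazole) gives tert-butyl(4-methoxy-2,3-dimethylphenoxy)dimethylsilane F2.
- **Coupling:** After directed ortho-lithiation beside the methoxy group (n-BuLi, TMEDA) and exchange of lithium for magnesium (MgBr2), F2 is coupled with 8 under Li2CuCl4 catalysis. This gives the fully protected aryl-octene F3.
- **Deprotection:** K2CO3 in methanol frees the phenol and the tertiary alcohol but not the primary TBS ether, giving the methoxyphenol carbinol F4.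
- **Ring closure and return:** PhI(OAc)2 in MeCN oxidises the 4-methoxyphenol, and the tethered hydroxyl traps the cation at C8a. The product is the mixed quinone monoketal 8a-methoxychromen-6-one F5. Zinc in acetic acid aromatises it reductively with loss of methanol to 18.

2. Step 8.
- **Risk:** The alkyne-to-vinylidene rearrangement at chromium and the attack of the hindered tertiary hydroxyl may be slower than the decay of the labile Cr(CO)5 solvate.
- **Approach:** The carbene carbon is made by the Fischer route and the ring by enolate alkylation plus alkoxy exchange. The fallback sets out from diol 6 and from 12 and comes back at 13.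
- **Building blocks:** MeLi and then Me3OBF4 convert 12 into pentacarbonyl(1-methoxyethylidene)chromium F6. Diol 6 is turned at −78 °C (Tf2O, 2,6-lutidine; then TMSOTf) into the silyl-protected primary triflate F7, which is used at once.
- **Alkylation and return:** Deprotonated F6 (n-BuLi, THF, −78 °C) is alkylated by F7 to the open-chain methoxycarbene complex F8. Mild acidic methanolysis of the TMS ether follows. Base-catalysed intramolecular exchange of methoxide for the tertiary alkoxide, with removal of methanol over molecular sieves, closes the ring to 13.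

3. Step 9.
- **Risk:** Liberated amine may add to the carbene carbon or to the new acceptor alkene. The amine base may also move the exocyclic double bond into the ring.
- **Approach:** An amine-free alkylation–elimination sequence sets out from 13 and comes back at 15.
- **Sequence:** Complex 13 is deprotonated (n-BuLi, THF, −78 °C) and alkylated with chloromethyl methyl ether to the 3-(methoxymethyl)oxan-2-ylidene complex F9. Brief contact with basic alumina eliminates methanol to give 15.

Further compounds
F1 | step 10 | 4-methoxy-2,3-dimethylphenol | COc1ccc(O)c(C)c1C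
F2 | step 10 | tert-butyl(4-methoxy-2,3-dimethylphenoxy)dimethylsilane | COc1ccc(O[Si](C)(C)C(C)(C)C)c(C)c1C
F3 | step 10 | (3S,6E)-8-(tert-butyldimethylsilyloxy)-1-[5-(tert-butyldimethylsilyloxy)-2-methoxy-3,4-dimethylphenyl]-3,7-dimethyl-3-(trimethylsilyloxy)oct-6-ene | CC(C)(C)[Si](C)(C)OC/C(C)=C/CC[C@](C)(O[Si](C)(C)C)CCc1cc(O[Si](C)(C)C(C)(C)C)c(C)c(C)c1OC
F4 | step 10 | (3S,6E)-8-(tert-butyldimethylsilyloxy)-1-(5-hydroxy-2-methoxy-3,4-dimethylphenyl)-3,7-dimethyloct-6-en-3-ol | CC(C)(C)[Si](C)(C)OC/C(C)=C/CC[C@](C)(O)CCc1cc(O)c(C)c(C)c1OC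
F5 | step 10 | (2S)-2-[(3E)-5-(tert-butyldimethylsilyloxy)-4-methylpent-3-en-1-yl]-8a-methoxy-2,7,8-trimethyl-2,3,4,8a-tetrahydro-6H-chromen-6-one, C8a epimers | CC(C)(C)[Si](C)(C)OC/C(C)=C/CC[C@@]1(C)CCC2=CC(=O)C(C)=C(C)C2(OC)O1
F6 | step 8 | pentacarbonyl(1-methoxyethylidene)chromium(0) | COC(C)=[Cr](=C=O)(=C=O)(=C=O)(=C=O)=C=O
F7 | step 8 | (3S,6E)-8-(tert-butyldimethylsilyloxy)-3,7-dimethyl-3-(trimethylsilyloxy)oct-6-en-1-yl trifluoromethanesulfonate | CC(C)(C)[Si](C)(C)OC/C(C)=C/CC[C@](C)(O[Si](C)(C)C)CCOS(=O)(=O)C(F)(F)F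
F8 | step 8 | pentacarbonyl[(5R,8E)-10-(tert-butyldimethylsilyloxy)-1-methoxy-5,9-dimethyl-5-(trimethylsilyloxy)dec-8-en-1-ylidene]chromium(0) | CC(C)(C)[Si](C)(C)OC/C(C)=C/CC[C@](C)(O[Si](C)(C)C)CCCC(OC)=[Cr](=C=O)(=C=O)(=C=O)(=C=O)=C=O
F9 | step 9 | pentacarbonyl{(6S)-6-[(3E)-5-(tert-butyldimethylsilyloxy)-4-methylpent-3-en-1-yl]-3-(methoxymethyl)-6-methyloxan-2-ylidene}chromium(0), C3 epimers | CC(C)(C)[Si](C)(C)OC/C(C)=C/CC[C@@]1(C)CCC(COC)C(=[Cr](=C=O)(=C=O)(=C=O)(=C=O)=C=O)O1
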